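# Total synthesis of CNP0149861.1 by a terminal cyclase bicyclisation of a farnesyl arene sulfate

## Analysis of the target

Compound 18 is a sesquiterpenyl arene. A trans-fused decalin (ring A: C1–C5 and C10; ring B: C5–C10, drimane numbering) carries a gem-dimethyl group at C4, an angular methyl at C10 and a secondary methyl at C8, and is joined through an exocyclic E-configured C9=C11 double bond to a pentasubstituted benzene (C1′–C6′). The arene bears a hydrogen sulfate on O2′, a formyl group on C3′ and a free catechol on C4′ and C5′; only C6′ carries hydrogen. There are three stereocentres, C5 (S), C8 (S) and C10 (S): H5 is α and the C10 methyl β (trans fusion), and the C8 methyl is β and axial, syn-diaxial to the C10 methyl, so that the small equatorial H8 lies in the plane of the alkene next to the aryl group. The sensitive groups are the aryl sulfate (lost by acid solvolysis), the catechol (air oxidation), the aldehyde flanked by two oxygens, and the electron-rich styrene, whose protonation at C11 would give a C9 cation free to rearrange. The synthesis is hard because the alkene sits between a quaternary and a tertiary carbon, the C8 methyl is axial, and three phenolic oxygens must end in two different states while acid, hydrogenation and oxidants are excluded late in the route. The strategy rests on the fact that 18 has the formula and carbon connectivity of a (2E,6E)-farnesyl arene once the bonds C4–C5 and C9–C10 are cut. The α-hydrogen at C8 together with the C9=C11 unsaturation is what a C8 cation leaves behind when it takes H9 and the resulting C9 cation loses a C11 proton, so the decalin, its three stereocentres and the alkene can all be written by one folding of an achiral chain.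

## Retrosynthetic reasoning

**18 ⇒ 15.** The bonds C4–C5 and C9–C10 are cut, H8 is returned to C9 and one hydrogen to C11. These are the only two cuts that turn the decalin into an unbranched all-E isoprenoid chain; all three stereocentres disappear and no oxidation level changes, so 15 is an achiral isomer of 18. The forward reaction has to protonate the terminal alkene, close rings A and B in one fold, shift H9 to C8 and remove a C11 proton, all in one enantiomeric sense. Only an enzyme pocket can be expected to do that, and because the arene of 15 is already complete, nothing needs to follow.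

**15 ⇒ 14 ⇒ 13.** The two O–Si bonds and then the O–S bond are cut. The catechol has to be unmasked in the presence of an aryl sulfate and a triene, which rules out acid (solvolysis, cyclisation) and hydrogenolysis; aryl silyl ethers fall to fluoride and answer this. Working back, the sulfate goes on when O2′–H is the only free hydroxyl, so that no selectivity among the three oxygens is asked of the sulfation.

**13 ⇒ 11.** The C3′–CHO bond is cut. In 11 the free O2′–H has one ortho carbon left, C3′, so a phenoxide-directed formylation can go nowhere else. The formyl group is placed after the farnesyl chain because an aldehyde would not survive the aryllithium needed for the C–C coupling, and it is directed by the phenol rather than by lithiation because a carbanion next to the O4′ silyl ether would invite silyl migration.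

**11 ⇒ 10 ⇒ 6 + 7.** After the O2′ acetal is put back, the aryl–allyl bond C1′–C11 is cut. This is the one C–C bond between the two commercial carbon blocks; it leads to farnesyl bromide 7, which carries both E alkenes ready-made, and to aryl bromide 6. The forward reaction (6 to aryllithium 8 to arylcopper 9, then 7) must substitute at the primary allylic carbon without transposition and without touching the alkene geometry.

**6 ⇒ 5 ⇒ 4.** The C–Br bond is cut, then the acetal O–C bond. In 5 the carbon para to the O4′ silyl ether and ortho to the O2′ acetal is the only position that is doubly activated and unhindered, so electrophilic bromination marks C1′. The acetal on O2′ is needed only to carry the phenol through the organometallic step and to hold the aryllithium by chelation.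

**4 ⇒ 2 ⇒ 1.** The O2′–C1 oxygen is traced back to a formyl carbon, and the silyl ethers to the free catechol of 1. An unprotected trihydroxybenzene would give no handle to tell the three oxygens apart. In 1 the future O2′ is still a carbon substituent while the catechol is silylated, and an aryl-migrating oxidation then turns it into the phenol, so the O2′ versus O4′/O5′ differentiation is in place from the first step.

## Alternatives that were turned down

**Alternative 1:** The arene is disconnected instead of the decalin: C1′–C6′ and C3′–C4′ are cut, leading to methyl ketone A2 and methyl acrylate A3. In the forward key step a tert-butoxide base would bring about Michael addition of the substituted α-carbon of A2 (C1′) to A3, and Claisen closure from the methyl carbon (C3′) onto the ester would give the cyclohexane-1,3-dione A1, to be aromatised later.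
- In its favour: both bond formations are classical enolate chemistry, the decalin stereocentres would be bought with a terpene, and on the certainty of the key step this route is stronger than the chosen one.
- Against it: A1 has oxygen only at C2′ and C4′. After aromatisation the C5′ oxygen and the C3′ formyl group must still be added, and the sulfation must then tell O2′ from O4′, two oxygens that are both ortho to the formyl group.
- A1 is saturated at C9–C11, so the styrene has to be made by dehydrogenation next to an oxidisable trioxygenated ring.
- The Michael step needs the more substituted enolate of a methyl ketone, which competes with the methyl enolate, and A2 with its axial C8 methyl is itself a multistep target.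
- Comparison: many more steps, with the hardest features (alkene, oxygen pattern) postponed. The chosen strategy gives up the precedent but builds the full oxygen pattern on a simple benzene and makes rings, stereocentres and alkene in the last step.

**Alternative 2:** The C9=C11 bond is disconnected as a two-stage carbonyl–olefin exchange between the exocyclic alkene A5 and the aryl aldehyde A6. In the forward key step, irradiation near 300–350 nm would give the spiro-oxetane A4 (C9–C11 and O–CH2 bonds formed), and a later cycloreversion in the other sense would release the styrene.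
- In its favour: it is convergent, it attacks the hindered alkene directly, the two new stereocentres of A4 are irrelevant, and no strong acid or base is needed for the union. On convergence it is equal to or better than the chosen route.
- Against it: the C–C bond must form at C9 between the quaternary C10 and C8, and an oxygen-rich aryl aldehyde is a weak partner in this photocycloaddition.
- The cycloreversion must break the pair of bonds that was not formed; this usually needs acid or heat, under which a C9 cation can undergo methyl or hydride shifts, and nothing but thermodynamics sets the alkene geometry.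
- A5 must first be made enantiopure with the axial C8 methyl. The three acetates of A6 are equivalent, so O2′ cannot be singled out for sulfation, and the C3′ formyl group is still missing.
- Comparison: two uncertain steps instead of one, followed by the whole arene endgame on a sensitive styrene. The chosen strategy puts its single uncertain step last, with nothing after it.

**Alternative 3:** The bonds C5–C10 and C8–C9 are cut, leading to the aryl trienone A8. In the forward key step a chiral boron Lewis acid would catalyse an intramolecular Diels–Alder reaction that closes rings A and B together and gives the trans-fused adduct A7.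
- In its favour: the reaction class is known, catalytic and enantioselective, and it sets C5, C8 and C10 in one step. On precedent it is clearly stronger than the chosen route.
- Against it: the C5–C10 bond joins a diene terminus next to the quaternary C4 to a fully substituted dienophile carbon, so three contiguous crowded centres meet in the transition state.
- A β,β-disubstituted aryl enone is a weak dienophile, its ortho acetal oxygen competes for the Lewis acid, and the acetal protecting groups must survive that acid. Trans fusion and the C8 configuration depend on an endo/exo preference that the structure does not guarantee.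
- After A7 the C6=C7 bond must be hydrogenated and the ketone converted into the C9=C11 alkene, which destroys the C9 centre just made. A catechol acetal must then be cleaved by acid beside the styrene, and formylation and sulfation still follow.
- Comparison: better precedent, but a long and acid-dependent endgame. The chosen strategy offers a fully decorated, achiral precursor and no post-cyclisation chemistry.

Key step: step 10

## Route

Remark on the chemistry: the aryl sulfate monoesters 14, 15 and 18 are drawn as hydrogen sulfates to match the target. They are monoanions at the pH of every step, are handled as sodium salts, and 18 is released as the free acid only by ion exchange at the end.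

Numbering: terpenoid carbons follow drimane (C11 on C9, C12 the methyl on C8); the same numbers are kept in the open chain, so C11 is the benzylic CH2 and C3=C4 the terminal alkene. The arene is C1′–C6′, with C1′ bearing C11.

Step 1
Reactants: 1 3,4-dihydroxybenzaldehyde
Product: 2 3,4-bis(tert-butyldimethylsilyloxy)benzaldehyde
Conditions: TBSCl (2.4 equiv), imidazole (5 equiv), DMF, 0 °C to rt
Reagents that add atoms: tert-butyldimethylsilyl chloride, CC(C)(C)[Si](C)(C)Cl
Why: Standard imidazole-mediated silylation of phenols; both catechol oxygens react while the formyl group, which marks the future O2′, stays untouched.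

Step 2
Reactants: 2 3,4-bis(tert-butyldimethylsilyloxy)benzaldehyde
Product: 4 3,4-bis(tert-butyldimethylsilyloxy)phenol, via aryl formate 3 (not isolated)
Conditions: mCPBA (1.3 equiv), CH2Cl2, 0 °C to rt; then Et3N (0.2 equiv), MeOH, 0 °C
Reagents that add atoms: meta-chloroperbenzoic acid, OOC(=O)c1cccc(Cl)c1
Why: Baeyer–Villiger (Dakin-type) oxidation, in which the aryl group with a para silyloxy donor migrates in preference to hydrogen; the aryl formate is methanolysed much faster than an aryl silyl ether is attacked.

Step 3
Reactants: 4 3,4-bis(tert-butyldimethylsilyloxy)phenol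
Product: 5 1,2-bis(tert-butyldimethylsilyloxy)-4-(methoxymethoxy)benzene
Conditions: MOMCl (1.5 equiv), iPr2NEt (2 equiv), CH2Cl2, 0 °C to rt
Reagents that add atoms: chloromethyl methyl ether, COCCl
Why: O-Alkylation of the phenol by the oxocarbenium-type electrophile; the acetal later withstands the aryllithium and chelates it.

Step 4
Reactants: 5 1,2-bis(tert-butyldimethylsilyloxy)-4-(methoxymethoxy)benzene
Product: 6 1-bromo-4,5-bis(tert-butyldimethylsilyloxy)-2-(methoxymethoxy)benzene
Conditions: NBS (1.05 equiv), MeCN, 0 °C
Reagents that add atoms: N-bromosuccinimide, O=C1CCC(=O)N1Br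
Why: Electrophilic aromatic bromination at the carbon ortho to the acetal oxygen and para to a silyloxy group (the future C1′); the other doubly activated carbon lies between two oxygen substituents and is shielded.

Step 5
Reactants: 6 1-bromo-4,5-bis(tert-butyldimethylsilyloxy)-2-(methoxymethoxy)benzene; 7 (2E,6E)-farnesyl bromide
Product: 10 1,2-bis(tert-butyldimethylsilyloxy)-4-(methoxymethoxy)-5-[(2E,6E)-3,7,11-trimethyldodeca-2,6,10-trien-1-yl]benzene, via aryllithium 8 (not isolated), via arylcopper 9 (not isolated)
Conditions: n-BuLi (1.05 equiv), THF, −78 °C; CuBr·SMe2 (1.0 equiv), −78 to −40 °C; 7 (1.1 equiv), −78 to 0 °C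
Reagents that add atoms: none
Why: Bromine–lithium exchange outruns any deprotonation and gives an aryllithium held by the ortho acetal; transmetalation to monovalent copper tempers its basicity, and the arylcopper displaces bromide at the primary carbon of 7 (copper-mediated allylic substitution, SN2 regiochemistry because the γ-carbon is fully substituted), leaving both E alkenes untouched.

Step 6
Reactants: 10 1,2-bis(tert-butyldimethylsilyloxy)-4-(methoxymethoxy)-5-[(2E,6E)-3,7,11-trimethyldodeca-2,6,10-trien-1-yl]benzene
Product: 11 4,5-bis(tert-butyldimethylsilyloxy)-2-[(2E,6E)-3,7,11-trimethyldodeca-2,6,10-trien-1-yl]phenol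
Conditions: ZnBr2 (1 equiv), n-PrSH (2 equiv), CH2Cl2, 0 °C, 10 min
Reagents that add atoms: none
Why: Lewis-acid-assisted acetal cleavage in which the thiol captures the methoxymethyl cation; the treatment is short and non-protic, so aryl silyl ethers and trisubstituted alkenes should stay intact and the ortho-allyl phenol should not close to a chroman.

Step 7
Reactants: 11 4,5-bis(tert-butyldimethylsilyloxy)-2-[(2E,6E)-3,7,11-trimethyldodeca-2,6,10-trien-1-yl]phenol
Product: 13 2,3-bis(tert-butyldimethylsilyloxy)-6-hydroxy-5-[(2E,6E)-3,7,11-trimethyldodeca-2,6,10-trien-1-yl]benzaldehyde, via hydroxymethylphenol 12 (not isolated)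
Conditions: MgCl2 (2 equiv), Et3N (4 equiv), (CH2O)n (6 equiv), THF, 65 °C
Reagents that add atoms: paraformaldehyde (as formaldehyde), C=O
Why: Casnati–Skattebøl ortho-formylation: the magnesium phenoxide delivers formaldehyde to the only free ortho carbon, C3′, and the magnesium alkoxide of 12 passes a hydride to a second formaldehyde (Oppenauer-type redox), so no external oxidant meets the triene; aryl silyl ethers and isolated alkenes tolerate these conditions.

Step 8
Reactants: 13 2,3-bis(tert-butyldimethylsilyloxy)-6-hydroxy-5-[(2E,6E)-3,7,11-trimethyldodeca-2,6,10-trien-1-yl]benzaldehyde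
Product: 14 3,4-bis(tert-butyldimethylsilyloxy)-2-formyl-6-[(2E,6E)-3,7,11-trimethyldodeca-2,6,10-trien-1-yl]phenyl hydrogen sulfate
Conditions: SO3·pyridine (4 equiv), pyridine, 40 °C; then aq. NaHCO3
Reagents that add atoms: sulfur trioxide–pyridine complex, [O-]S(=O)(=O)[n+]1ccccc1
Why: O-Sulfonation of a phenol by a sulfur trioxide–amine complex; O2′–H is the only free hydroxyl, so no selectivity is required, and warming with excess reagent should overcome its hydrogen bond to the formyl group.

Step 9
Reactants: 14 3,4-bis(tert-butyldimethylsilyloxy)-2-formyl-6-[(2E,6E)-3,7,11-trimethyldodeca-2,6,10-trien-1-yl]phenyl hydrogen sulfate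
Product: 15 2-formyl-3,4-dihydroxy-6-[(2E,6E)-3,7,11-trimethyldodeca-2,6,10-trien-1-yl]phenyl hydrogen sulfate
Conditions: KHF2 (3 equiv), MeOH, rt, argon; C18 chromatography
Reagents that add atoms: none
Why: Fluoride-induced desilylation, fast for aryl silyl ethers because phenoxide is a good leaving group; the medium is neither acidic enough to solvolyse the sulfate or protonate the triene nor basic enough to harm the aldehyde, and air is excluded to spare the catechol.

Step 10
Reactants: 15 2-formyl-3,4-dihydroxy-6-[(2E,6E)-3,7,11-trimethyldodeca-2,6,10-trien-1-yl]phenyl hydrogen sulfate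
Product: 18 2-formyl-3,4-dihydroxy-6-{(E)-[(2S,4aS,8aS)-2,5,5,8a-tetramethyloctahydronaphthalen-1(2H)-ylidene]methyl}phenyl hydrogen sulfate, via C8 cation 16 (not isolated), via C9 cation 17 (not isolated)
Conditions: squalene–hopene cyclase variant (Alicyclobacillus acidocaldarius enzyme, E. coli whole cells), citrate buffer (Na3C6H5O7/citric acid) pH 6.0, Triton X-100 (0.2%), 40 °C; C18 chromatography; H+-form ion exchange
Reagents that add atoms: none
Why: Proposed new method: a class 2 terpene cyclase of the squalene–hopene type should bind 15 in a chair–chair fold with the sulfated arene at the mouth of the channel and protonate C3 of the terminal alkene from its catalytic aspartic acid; C5 then attacks C4 and C9 attacks C10, each closure 6-endo with anti addition across an E double bond, which gives ring A, ring B and the trans-decalin C8 cation 16. The axial H9 on the α face lies parallel to the empty orbital at C8 and should migrate suprafacially to give the C9 cation 17, from which an active-site base takes a C11 proton to leave the arene-conjugated alkene. The closest known reaction type is the bicyclisation of farnesylated phenols and of homofarnesol by squalene–hopene cyclases, which ends by heteroatom capture at C8; a hydride shift followed by proton loss is the ending used by related class 2 diterpene cyclases that form halimadienyl and clerodienyl skeletons, so each half of the cascade has a counterpart but their combination on this substrate has none. C5 and C10 are set relative to each other by the E geometry of the C5=C10 alkene and the chair fold (anti addition, hence H5 α and C10 methyl β), and in the absolute sense by the pocket, which in this enzyme family enforces the fold leading to that series. C8 is set by the hydride, which can only arrive on the α face from which it departs at C9, so the C8 methyl is forced into the axial β position. The alkene should be E because the aryl group turns away from the quaternary C10 towards the small equatorial H8. The step needs selectivity in how the cascade ends: the sulfate on O2′ removes the only oxygen that could close an ether ring onto C8, the formyl group para to C6′ deactivates the one free ring carbon towards Friedel–Crafts closure, and a charge at C9 acidifies the benzylic C11 hydrogens, so the substrate itself favours the wanted exit. Keeping water and any base away from C7 and C12 while 16 waits for the hydride shift is the task of the variant, to be found by screening active-site libraries.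

## Compound list

1 | 3,4-dihydroxybenzaldehyde | O=Cc1ccc(O)c(O)c1 | starting material
2 | 3,4-bis(tert-butyldimethylsilyloxy)benzaldehyde | O=Cc1ccc(O[Si](C)(C)C(C)(C)C)c(O[Si](C)(C)C(C)(C)C)c1 | intermediate
3 | 3,4-bis(tert-butyldimethylsilyloxy)phenyl formate | O=COc1ccc(O[Si](C)(C)C(C)(C)C)c(O[Si](C)(C)C(C)(C)C)c1 | intermediate (not isolated)
4 | 3,4-bis(tert-butyldimethylsilyloxy)phenol | Oc1ccc(O[Si](C)(C)C(C)(C)C)c(O[Si](C)(C)C(C)(C)C)c1 | intermediate
5 | 1,2-bis(tert-butyldimethylsilyloxy)-4-(methoxymethoxy)benzene | COCOc1ccc(O[Si](C)(C)C(C)(C)C)c(O[Si](C)(C)C(C)(C)C)c1 | intermediate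
6 | 1-bromo-4,5-bis(tert-butyldimethylsilyloxy)-2-(methoxymethoxy)benzene | COCOc1cc(O[Si](C)(C)C(C)(C)C)c(O[Si](C)(C)C(C)(C)C)cc1Br | intermediate
7 | (2E,6E)-farnesyl bromide, (2E,6E)-1-bromo-3,7,11-trimethyldodeca-2,6,10-triene | CC(C)=CCC/C(C)=C/CC/C(C)=C/CBr | starting material
8 | [4,5-bis(tert-butyldimethylsilyloxy)-2-(methoxymethoxy)phenyl]lithium | COCOc1cc(O[Si](C)(C)C(C)(C)C)c(O[Si](C)(C)C(C)(C)C)cc1[Li] | intermediate (not isolated)
9 | [4,5-bis(tert-butyldimethylsilyloxy)-2-(methoxymethoxy)phenyl]copper | COCOc1cc(O[Si](C)(C)C(C)(C)C)c(O[Si](C)(C)C(C)(C)C)cc1[Cu] | intermediate (not isolated)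
10 | 1,2-bis(tert-butyldimethylsilyloxy)-4-(methoxymethoxy)-5-[(2E,6E)-3,7,11-trimethyldodeca-2,6,10-trien-1-yl]benzene | CC(C)=CCC/C(C)=C/CC/C(C)=C/Cc1cc(O[Si](C)(C)C(C)(C)C)c(O[Si](C)(C)C(C)(C)C)cc1OCOC | intermediate
11 | 4,5-bis(tert-butyldimethylsilyloxy)-2-[(2E,6E)-3,7,11-trimethyldodeca-2,6,10-trien-1-yl]phenol | CC(C)=CCC/C(C)=C/CC/C(C)=C/Cc1cc(O[Si](C)(C)C(C)(C)C)c(O[Si](C)(C)C(C)(C)C)cc1O | intermediate
12 | 3,4-bis(tert-butyldimethylsilyloxy)-2-(hydroxymethyl)-6-[(2E,6E)-3,7,11-trimethyldodeca-2,6,10-trien-1-yl]phenol (formed as its magnesium salt) | CC(C)=CCC/C(C)=C/CC/C(C)=C/Cc1cc(O[Si](C)(C)C(C)(C)C)c(O[Si](C)(C)C(C)(C)C)c(CO)c1O | intermediate (not isolated)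
13 | 2,3-bis(tert-butyldimethylsilyloxy)-6-hydroxy-5-[(2E,6E)-3,7,11-trimethyldodeca-2,6,10-trien-1-yl]benzaldehyde | CC(C)=CCC/C(C)=C/CC/C(C)=C/Cc1cc(O[Si](C)(C)C(C)(C)C)c(O[Si](C)(C)C(C)(C)C)c(C=O)c1O | intermediate
14 | 3,4-bis(tert-butyldimethylsilyloxy)-2-formyl-6-[(2E,6E)-3,7,11-trimethyldodeca-2,6,10-trien-1-yl]phenyl hydrogen sulfate | CC(C)=CCC/C(C)=C/CC/C(C)=C/Cc1cc(O[Si](C)(C)C(C)(C)C)c(O[Si](C)(C)C(C)(C)C)c(C=O)c1OS(=O)(=O)O | intermediate
15 | 2-formyl-3,4-dihydroxy-6-[(2E,6E)-3,7,11-trimethyldodeca-2,6,10-trien-1-yl]phenyl hydrogen sulfate | CC(C)=CCC/C(C)=C/CC/C(C)=C/Cc1cc(O)c(O)c(C=O)c1OS(=O)(=O)O | intermediate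
16 | bicyclic C8 cation: trans-decalin with 5α-H, 10β-methyl, 9α-H and 9β-arylmethyl, charge at C8 (drawn as zwitterion with the sulfate) | C[C+]1CC[C@H]2C(C)(C)CCC[C@]2(C)[C@H]1Cc1cc(O)c(O)c(C=O)c1OS(=O)(=O)[O-] | intermediate (not isolated)
17 | bicyclic C9 cation: trans-decalin with 5α-H, 10β-methyl, 8α-H and 8β-methyl, charge at C9 (drawn as zwitterion with the sulfate) | C[C@H]1CC[C@H]2C(C)(C)CCC[C@]2(C)[C+]1Cc1cc(O)c(O)c(C=O)c1OS(=O)(=O)[O-] | intermediate (not isolated)
18 | 2-formyl-3,4-dihydroxy-6-{(E)-[(2S,4aS,8aS)-2,5,5,8a-tetramethyloctahydronaphthalen-1(2H)-ylidene]methyl}phenyl hydrogen sulfate (5S,8S,10S in drimane numbering) | C[C@H]1CC[C@H]2C(C)(C)CCC[C@]2(C)/C1=C/c1cc(O)c(O)c(C=O)c1OS(=O)(=O)O | target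

## Step count and least certain steps

Total: 10 steps. Longest linear sequence: 10 steps (1 to 18; 7 enters at step 5).

**Step 10 (key step).** The sulfated, doubly ortho-substituted head group may fail to enter the substrate channel. If it binds, the cascade may stop early through proton loss from C7 or C12 or through hydration at C8 before the hydride migrates, or it may halt after ring A. A change of substrate form would still depend on the same unproven ending, so the fallback leaves cationic cyclisation altogether and joins two halves by known polar chemistry. It sets out from aryl bromide 6 and returns at 18. Commercial (−)-drimenol F1 would be hydrogenated (H2, PtO2, EtOAc); hydrogen should arrive on the α face, away from the angular methyl, and give (8S)-driman-11-ol F2 with the axial 8β-methyl. Oxidation with Dess–Martin periodinane would give (8S)-driman-11-al F3. Aryllithium 8, made from 6 with n-BuLi as in step 5, would add to F3 to give the benzylic carbinol F4 (either C11 epimer serves). Dehydration with the Burgess reagent can only remove H9 and should favour the E-styrene F5, in which the aryl group avoids C10. The arene would then be finished as in steps 6 to 9: acetal cleavage (ZnBr2, n-PrSH) to the styryl phenol F6, magnesium-mediated ortho-formylation to the salicylaldehyde F7, sulfation with SO3·pyridine to the silylated sulfate F8, and desilylation with KHF2 in MeOH to 18.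

**Step 7.** Formylation at a ring carbon flanked by the bulky O4′ silyl ether may be slow, and prolonged heating with the amine base and the methanol formed may strip that silyl group, which would cost the O2′/O4′ differentiation. The fallback sets out from 11 and returns at 13, building the carbon in two redox-separated stages with boron as the template. Phenylboronic acid and paraformaldehyde with catalytic propionic acid in hot toluene would give the 2-phenyl-4H-1,3,2-benzodioxaborin F9 by intramolecular delivery to C3′. Exchange with propane-1,3-diol would release 12, this time isolated, and MnO2 in CH2Cl2 would oxidise the benzylic alcohol to 13.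

**Step 5.** Allylic transposition (attack at the γ-carbon), homocoupling of the allylic bromide, or partial loss of E geometry through ionisation of 7 may lower the yield of the linear product. The fallback sets out from 6 and returns at 10, replacing the copper-mediated substitution by a palladium-catalysed cross-coupling. Aryllithium 8 would be quenched with 2-isopropoxy-4,4,5,5-tetramethyl-1,3,2-dioxaborolane to give the aryl pinacol boronate F10, and Suzuki–Miyaura coupling of F10 with 7 (Pd(PPh3)4 as the zerovalent palladium source, K3PO4, THF/H2O, 60 °C) would form the C1′–C11 bond at the less hindered allyl terminus.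

**Step 8.** Sulfation of the hydrogen-bonded phenol between the formyl group and the farnesyl chain may be incomplete, and the monoester may be lost during isolation from the pyridinium medium. The fallback sets out from 13 and returns at 14, using a neutral sulfate diester as a carrier. 2,2,2-Trichloroethyl chlorosulfate with DMAP and Et3N in THF would give the aryl trichloroethyl sulfate F11, which can be purified on silica, and Zn with HCO2NH4 in MeOH would remove the trichloroethyl group reductively to give 14.

## Further compounds

F1 | step 10 | (−)-drimenol, drim-7-en-11-ol (5α-H, 9β-CH2OH, 10β-methyl) | CC1=CC[C@H]2C(C)(C)CCC[C@]2(C)[C@H]1CO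
F2 | step 10 | (8S)-driman-11-ol (8β-methyl, 9β-CH2OH) | C[C@H]1CC[C@H]2C(C)(C)CCC[C@]2(C)[C@H]1CO
F3 | step 10 | (8S)-driman-11-al (8β-methyl) | C[C@H]1CC[C@H]2C(C)(C)CCC[C@]2(C)[C@H]1C=O
F4 | step 10 | [4,5-bis(tert-butyldimethylsilyloxy)-2-(methoxymethoxy)phenyl][(8S)-driman-9-yl]methanol (C11 epimers) | C[C@H]1CC[C@H]2C(C)(C)CCC[C@]2(C)[C@H]1C(O)c1cc(O[Si](C)(C)C(C)(C)C)c(O[Si](C)(C)C(C)(C)C)cc1OCOC
F5 | step 10 | 1,2-bis(tert-butyldimethylsilyloxy)-4-(methoxymethoxy)-5-{(E)-[(2S,4aS,8aS)-2,5,5,8a-tetramethyloctahydronaphthalen-1(2H)-ylidene]methyl}benzene | C[C@H]1CC[C@H]2C(C)(C)CCC[C@]2(C)/C1=C/c1cc(O[Si](C)(C)C(C)(C)C)c(O[Si](C)(C)C(C)(C)C)cc1OCOC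
F6 | step 10 | 4,5-bis(tert-butyldimethylsilyloxy)-2-{(E)-[(2S,4aS,8aS)-2,5,5,8a-tetramethyloctahydronaphthalen-1(2H)-ylidene]methyl}phenol | C[C@H]1CC[C@H]2C(C)(C)CCC[C@]2(C)/C1=C/c1cc(O[Si](C)(C)C(C)(C)C)c(O[Si](C)(C)C(C)(C)C)cc1O
F7 | step 10 | 2,3-bis(tert-butyldimethylsilyloxy)-6-hydroxy-5-{(E)-[(2S,4aS,8aS)-2,5,5,8a-tetramethyloctahydronaphthalen-1(2H)-ylidene]methyl}benzaldehyde | C[C@H]1CC[C@H]2C(C)(C)CCC[C@]2(C)/C1=C/c1cc(O[Si](C)(C)C(C)(C)C)c(O[Si](C)(C)C(C)(C)C)c(C=O)c1O
F8 | step 10 | 3,4-bis(tert-butyldimethylsilyloxy)-2-formyl-6-{(E)-[(2S,4aS,8aS)-2,5,5,8a-tetramethyloctahydronaphthalen-1(2H)-ylidene]methyl}phenyl hydrogen sulfate | C[C@H]1CC[C@H]2C(C)(C)CCC[C@]2(C)/C1=C/c1cc(O[Si](C)(C)C(C)(C)C)c(O[Si](C)(C)C(C)(C)C)c(C=O)c1OS(=O)(=O)O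
F9 | step 7 | 5,6-bis(tert-butyldimethylsilyloxy)-2-phenyl-8-[(2E,6E)-3,7,11-trimethyldodeca-2,6,10-trien-1-yl]-4H-1,3,2-benzodioxaborin | CC(C)=CCC/C(C)=C/CC/C(C)=C/Cc1cc(O[Si](C)(C)C(C)(C)C)c(O[Si](C)(C)C(C)(C)C)c2COB(c3ccccc3)Oc12
F10 | step 5 | 2-[4,5-bis(tert-butyldimethylsilyloxy)-2-(methoxymethoxy)phenyl]-4,4,5,5-tetramethyl-1,3,2-dioxaborolane | COCOc1cc(O[Si](C)(C)C(C)(C)C)c(O[Si](C)(C)C(C)(C)C)cc1B1OC(C)(C)C(C)(C)O1
F11 | step 8 | 3,4-bis(tert-butyldimethylsilyloxy)-2-formyl-6-[(2E,6E)-3,7,11-trimethyldodeca-2,6,10-trien-1-yl]phenyl 2,2,2-trichloroethyl sulfate | CC(C)=CCC/C(C)=C/CC/C(C)=C/Cc1cc(O[Si](C)(C)C(C)(C)C)c(O[Si](C)(C)C(C)(C)C)c(C=O)c1OS(=O)(=O)OCC(Cl)(Cl)Cl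
A1 | alternative 1 | 4-[(8S)-driman-11-yl]cyclohexane-1,3-dione (8β-methyl, 9β-CH2; ring C1′ epimers) | C[C@H]1CC[C@H]2C(C)(C)CCC[C@]2(C)[C@H]1C[C@H]3CCC(=O)CC3=O
A2 | alternative 1 | 1-[(8S)-driman-11-yl]propan-2-one (8β-methyl, 9β side chain) | C[C@H]1CC[C@H]2C(C)(C)CCC[C@]2(C)[C@H]1CCC(C)=O
A3 | alternative 1 | methyl acrylate | C=CC(=O)OC
A4 | alternative 2 | 2-(2,4,5-triacetoxyphenyl)oxetane spiro-fused at its C3 to C9 of the (8S)-decalin (one diastereomer drawn) | C[C@H]1CC[C@H]2C(C)(C)CCC[C@]2(C)[C@@]13CO[C@H]3c1cc(OC(C)=O)c(OC(C)=O)cc1OC(C)=O
A5 | alternative 2 | (8S)-drim-9(11)-ene, (2S,4aS,8aS)-2,5,5,8a-tetramethyl-1-methylidenedecahydronaphthalene | C[C@H]1CC[C@H]2C(C)(C)CCC[C@]2(C)C1=C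
A6 | alternative 2 | 2,4,5-triacetoxybenzaldehyde | CC(=O)Oc1cc(OC(C)=O)c(OC(C)=O)cc1C=O
A7 | alternative 3 | [6-(methoxymethoxy)-2,2-dimethyl-1,3-benzodioxol-5-yl] ketone of the trans-decalin with a C6=C7 double bond, 8β-methyl and 9β-aroyl group | C[C@H]1C=C[C@H]2C(C)(C)CCC[C@]2(C)[C@H]1C(=O)c1cc2OC(C)(C)Oc2cc1OCOC
A8 | alternative 3 | (2E,9E,11E)-1-[6-(methoxymethoxy)-2,2-dimethyl-1,3-benzodioxol-5-yl]-3,8,8-trimethyltrideca-2,9,11-trien-1-one | C/C=C/C=C/C(C)(C)CCC/C(C)=C/C(=O)c1cc2OC(C)(C)Oc2cc1OCOC
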